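**Retrosynthetic overview** (labdane numbering; target = (14S)-8α,14,15-trihydroxylabd-13(16)-en-19-oic acid)
- End game: the C19 acid comes from a chiral auxiliary ester by way of the C19 alcohol. The 8α-OH and 8β-methyl come from a C8=C17 alkene through its 8α,17-epoxide. The side chain is joined at C12–C13 by a B-alkyl Suzuki coupling of a C9-vinyl decalin with a bromovinyl dioxolane that brings C14 from the chiral pool.
- Key disconnection: C4–C5 and C9–C10 are cut together, which leads back to an open-chain 2-methyl-3-oxo-6,10-dienoate. Ring A closes first (C4–C5), ring B second (C10–C9), and the C8 radical ends as the C8=C17 alkene. These are the same two C–C bonds, made in the same order, as in the biosynthetic folding of the polyprenyl chain.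
- Enabling feature: C4 of ring A carries the carboxyl carbon C19 and lies next to C3. A temporary C3 ketone therefore makes C4–H the oxidisable α-position of a β-keto ester. C4, C5=C10 and C9=C8 are spaced head to tail, so each radical meets the next alkene in a six-membered chair, and the tertiary carbinol carbon C8 of ring B marks where the cascade ends.
- Temporary elements: the C3 ketone is removed via its tosylhydrazone, and the (−)-8-phenylmenthyl ester is removed by LiAlH4.
- The precursor is made from geraniol (C1, C5–C11, C17, C20) and a 2-methylacetoacetate (C2–C4, C18, C19).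

Key step: step 6

Assumption: the planar C4 radical of the (−)-8-phenylmenthyl ester is taken to react in its extended dicarbonyl conformer from the face not covered by the phenyl ring, which corresponds to the 5α-H/10β-methyl series; the two series are diastereomers and can be separated in any case.

**Step 1**
Reactants: 1 geraniol
Product: 2 geranyl tert-butyldiphenylsilyl ether
Conditions: TBDPSCl, imidazole, CH2Cl2, 0 °C to rt
Reagents that add atoms: tert-butyl(chloro)diphenylsilane, CC(C)(C)[Si](Cl)(c1ccccc1)c1ccccc1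
Why: Imidazole-promoted silylation of a primary allylic alcohol; the TBDPS ether is chosen because it should withstand the dianion of step 5 and the acetic acid of step 6.

**Step 2**
Reactants: 2 geranyl tert-butyldiphenylsilyl ether
Product: 3 (2E,6E)-8-(tert-butyldiphenylsilyloxy)-2,6-dimethylocta-2,6-dien-1-ol
Conditions: SeO2 (cat.), salicylic acid (cat.), t-BuOOH, CH2Cl2, 0 °C to rt
Reagents that add atoms: tert-butyl hydroperoxide, CC(C)(C)OO
Why: Selenium dioxide allylic oxidation (ene reaction, then [2,3]-sigmatropic shift) should attack the more electron-rich terminal alkene and give the E allylic alcohol, the other alkene being deactivated by its allylic oxygen.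

**Step 3**
Reactants: 3 (2E,6E)-8-(tert-butyldiphenylsilyloxy)-2,6-dimethylocta-2,6-dien-1-ol
Product: 4 (2E,6E)-8-bromo-3,7-dimethylocta-2,6-dienyl tert-butyldiphenylsilyl ether
Conditions: CBr4, PPh3, CH2Cl2, 0 °C
Reagents that add atoms: carbon tetrabromide, BrC(Br)(Br)Br
Why: The Appel reaction displaces the primary allylic alkoxyphosphonium ion by SN2, so both E alkenes should be kept without allylic transposition.

**Step 4**
Reactants: 5 ethyl 2-methylacetoacetate; 6 (−)-8-phenylmenthol
Product: 7 (−)-8-phenylmenthyl 2-methyl-3-oxobutanoate (both C2 epimers)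
Conditions: DMAP (cat.), toluene, reflux, ethanol distilled off
Reagents that add atoms: none
Why: DMAP-catalysed transesterification of an enolisable β-keto ester should work with hindered secondary alcohols and is driven by removal of ethanol.

**Step 5**
Reactants: 7 (−)-8-phenylmenthyl 2-methyl-3-oxobutanoate; 4 (2E,6E)-8-bromo-3,7-dimethylocta-2,6-dienyl tert-butyldiphenylsilyl ether
Product: 9 (−)-8-phenylmenthyl (6E,10E)-12-(tert-butyldiphenylsilyloxy)-2,6,10-trimethyl-3-oxododeca-6,10-dienoate (both C2 epimers), via lithium sodium dianion 8 (not isolated)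
Conditions: NaH, THF, 0 °C; n-BuLi, 0 °C; then 4, 0 °C; 1 M HCl quench
Reagents that add atoms: none
Why: Weiler-type γ-alkylation, in which the more reactive terminal carbanion of the β-keto ester dianion displaces the allylic bromide and forms C1–C2 with the alkene geometry retained.

**Step 6**
Reactants: 9 (−)-8-phenylmenthyl (6E,10E)-12-(tert-butyldiphenylsilyloxy)-2,6,10-trimethyl-3-oxododeca-6,10-dienoate
Product: 10 (−)-8-phenylmenthyl 11-(tert-butyldiphenylsilyloxy)-3-oxo-12,13,14,15,16-pentanorlabd-8(17)-en-19-oate (trans-decalin; 4α-methyl; 4β axial ester; 5α-H; 9α-H; 10β-methyl)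
Conditions: Mn(OAc)3·2H2O (2.2 equiv), Cu(OAc)2·H2O (1 equiv), degassed AcOH, rt; chromatographic removal of the minor diastereomer
Reagents that add atoms: none
Why: Mn(OAc)3 oxidises the enolisable C4–H of the β-keto ester to an electrophilic tertiary C4 radical, which bonds to C5; the tertiary C10 radical so formed bonds to C9, and the tertiary C8 radical is oxidised by Cu(OAc)2 with loss of a C17 hydrogen, the monovalent copper being returned to the divalent state by a second Mn(OAc)3. The closest known reaction type is the manganese triacetate/copper diacetate oxidative free-radical cyclisation of 2-methyl-3-oxo-6,10-dienoates to trans-decalones with an axial ester and an exocyclic methylene group, which is also known with 8-phenylmenthyl esters. Ring A closes 6-endo-trig through C4–C5 and ring B closes 6-endo-trig through C10–C9, 5-exo attack being disfavoured in both cases because the inner alkene carbons C10 and C8 are fully substituted and 6-endo attack gives a tertiary radical. The E geometry of both alkenes in a chair–chair fold sets 5α-H against 10β-methyl (trans fusion) and puts the C9 CH2OSi arm equatorial, and C4 takes the axial ester and the equatorial methyl group because the radical reacts in the extended conformer in which the ester carbon lies anti to the C3 oxygen. The absolute sense comes from the auxiliary, whose phenyl ring stacks over one face of the planar C4 radical so that C5 bonds to the open face. The step needs oxidation at C4–H only (secured by the 1,3-dicarbonyl acidity), termination toward C17 (secured by the preference of the copper-mediated elimination for the least hindered methyl hydrogen) and facial selectivity (secured by the auxiliary, the minor diastereomer being removable because the auxiliary makes the two series diastereomeric).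

**Step 7**
Reactants: 10 (−)-8-phenylmenthyl 11-(tert-butyldiphenylsilyloxy)-3-oxo-12,13,14,15,16-pentanorlabd-8(17)-en-19-oate
Product: 11 3-(p-toluenesulfonylhydrazone) of 10
Conditions: TsNHNH2, EtOH, reflux
Reagents that add atoms: p-toluenesulfonohydrazide, Cc1ccc(cc1)S(=O)(=O)NN
Why: Hydrazone condensation at the only ketone, a reaction known for 3-ketones flanked by a quaternary C4; the shielded axial ester should not be attacked by the weakly nucleophilic sulfonamide nitrogen.

**Step 8**
Reactants: 11 3-(p-toluenesulfonylhydrazone) of 10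
Product: 12 (−)-8-phenylmenthyl 11-(tert-butyldiphenylsilyloxy)-12,13,14,15,16-pentanorlabd-8(17)-en-19-oate
Conditions: catecholborane, CHCl3, −10 °C; then NaOAc·3H2O, reflux
Reagents that add atoms: none
Why: Caglioti-type deoxygenation, in which the borane delivers hydride to C=N and acetate then triggers loss of sulfinate and nitrogen to leave C3H2; catecholborane should not hydroborate the 1,1-disubstituted alkene at this temperature.

**Step 9**
Reactants: 12 (−)-8-phenylmenthyl 11-(tert-butyldiphenylsilyloxy)-12,13,14,15,16-pentanorlabd-8(17)-en-19-oate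
Product: 13 (−)-8-phenylmenthyl 11-hydroxy-12,13,14,15,16-pentanorlabd-8(17)-en-19-oate
Conditions: TBAF, THF, rt to 40 °C
Reagents that add atoms: none
Why: Fluoride-induced desilylation, which the hindered ester and the alkene should not notice.

**Step 10**
Reactants: 13 (−)-8-phenylmenthyl 11-hydroxy-12,13,14,15,16-pentanorlabd-8(17)-en-19-oate
Product: 14 (−)-8-phenylmenthyl 11-oxo-12,13,14,15,16-pentanorlabd-8(17)-en-19-oate
Conditions: Dess–Martin periodinane, CH2Cl2, 0 °C to rt
Reagents that add atoms: none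
Why: The Dess–Martin oxidation is base-free, so the β,γ-unsaturated aldehyde should keep its alkene position and its equatorial C9 configuration.

**Step 11**
Reactants: 14 (−)-8-phenylmenthyl 11-oxo-12,13,14,15,16-pentanorlabd-8(17)-en-19-oate
Product: 15 (−)-8-phenylmenthyl 13,14,15,16-tetranorlabda-8(17),11-dien-19-oate
Conditions: Ph3PCH3Br, KHMDS, THF, 0 °C; then 14, −78 °C to 0 °C
Reagents that add atoms: methyltriphenylphosphonium bromide, C[P+](c1ccccc1)(c1ccccc1)c1ccccc1.[Br-]
Why: Wittig methylenation adds C12; addition of the unstabilised ylide at low temperature should be faster than enolisation at C9, and the equatorial C9 substituent is in any case the more stable one.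

**Step 12**
Reactants: 15 (−)-8-phenylmenthyl 13,14,15,16-tetranorlabda-8(17),11-dien-19-oate
Product: 16 (−)-8-phenylmenthyl 8α,17-epoxy-13,14,15,16-tetranorlabd-11-en-19-oate
Conditions: mCPBA (1 equiv), CH2Cl2, 0 °C
Reagents that add atoms: 3-chloroperoxybenzoic acid, OOC(=O)c1cccc(Cl)c1
Why: In this Prilezhaev epoxidation the 1,1-disubstituted C8=C17 alkene is more nucleophilic than the vinyl group, and the peracid should come from the α face because the β face is screened by the axial C10 methyl group, which sets the C8–O bond α.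

**Step 13**
Reactants: 17 (S)-but-3-ene-1,2-diol
Product: 18 (S)-2,2-dimethyl-4-vinyl-1,3-dioxolane
Conditions: 2,2-dimethoxypropane, PPTS (cat.), CH2Cl2, rt
Reagents that add atoms: 2,2-dimethoxypropane, COC(C)(C)OC
Why: Acid-catalysed transacetalisation of a 1,2-diol, which does not touch the stereocentre that becomes C14.

**Step 14**
Reactants: 18 (S)-2,2-dimethyl-4-vinyl-1,3-dioxolane
Product: 19 (4R)-4-(1,2-dibromoethyl)-2,2-dimethyl-1,3-dioxolane (both CHBr epimers)
Conditions: Br2, CH2Cl2, −78 °C
Reagents that add atoms: bromine, BrBr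
Why: Electrophilic anti addition of bromine to a terminal alkene; the new CHBr centre is lost again in the next step.

**Step 15**
Reactants: 19 (4R)-4-(1,2-dibromoethyl)-2,2-dimethyl-1,3-dioxolane
Product: 20 (4R)-4-(1-bromovinyl)-2,2-dimethyl-1,3-dioxolane
Conditions: DBU, DMF, 60 °C
Reagents that add atoms: none
Why: E2 dehydrobromination of a vicinal dibromide with a neighbouring oxygen substituent should remove the more acidic CHBr hydrogen and expel the primary bromide, as in the preparation of 2-bromoacrolein acetals, to give the 2-bromo-1-alkene.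

**Step 16**
Reactants: 16 (−)-8-phenylmenthyl 8α,17-epoxy-13,14,15,16-tetranorlabd-11-en-19-oate; 20 (4R)-4-(1-bromovinyl)-2,2-dimethyl-1,3-dioxolane
Product: 22 (−)-8-phenylmenthyl (14S)-8α,17-epoxy-14,15-(isopropylidenedioxy)labd-13(16)-en-19-oate, via B-alkyl-9-BBN borane 21 (not isolated)
Conditions: 9-BBN, THF, rt to 40 °C; then 20, Pd(dppf)Cl2 (cat.), AsPh3 (cat.), Cs2CO3, DMF–H2O, rt to 50 °C
Reagents that add atoms: 9-borabicyclo[3.3.1]nonane, B1C2CCCC1CCC2 (its atoms stay only in 21)
Why: Anti-Markovnikov hydroboration puts boron on C12, and the B-alkyl Suzuki–Miyaura coupling with the 2-bromo-1-alkene (oxidative addition to zerovalent palladium, base-assisted transmetalation, reductive elimination) forms C12–C13 with the C13=C16 alkene in place and C14 untouched.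

**Step 17**
Reactants: 22 (−)-8-phenylmenthyl (14S)-8α,17-epoxy-14,15-(isopropylidenedioxy)labd-13(16)-en-19-oate
Product: 23 (14S)-14,15-(isopropylidenedioxy)labd-13(16)-ene-8α,19-diol
Conditions: LiAlH4, THF, 0 °C to reflux
Reagents that add atoms: none
Why: Hydride opens the epoxide by SN2 at the unhindered C17 methylene, leaving the 8α tertiary alcohol and the 8β-methyl group, and in the same operation reduces the axial ester to the C19 alcohol and releases the auxiliary; alkene and acetonide are inert.

**Step 18**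
Reactants: 23 (14S)-14,15-(isopropylidenedioxy)labd-13(16)-ene-8α,19-diol
Product: 24 (14S)-8α-hydroxy-14,15-(isopropylidenedioxy)labd-13(16)-en-19-al
Conditions: Dess–Martin periodinane, CH2Cl2, rt
Reagents that add atoms: none
Why: The Dess–Martin oxidation takes the only oxidisable hydroxyl group, the neopentyl primary C19 alcohol, while the tertiary 8-OH cannot react.

**Step 19**
Reactants: 24 (14S)-8α-hydroxy-14,15-(isopropylidenedioxy)labd-13(16)-en-19-al
Product: 25 (14S)-8α-hydroxy-14,15-(isopropylidenedioxy)labd-13(16)-en-19-oic acid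
Conditions: NaClO2, NaH2PO4, 2-methyl-2-butene, t-BuOH–H2O, rt
Reagents that add atoms: sodium chlorite, [Na+].[O-]Cl=O
Why: The Pinnick oxidation converts hindered, non-enolisable aldehydes to acids at mild pH, and the scavenger alkene protects the C13=C16 alkene from hypochlorous acid.

**Step 20**
Reactants: 25 (14S)-8α-hydroxy-14,15-(isopropylidenedioxy)labd-13(16)-en-19-oic acid
Product: 26 (14S)-8α,14,15-trihydroxylabd-13(16)-en-19-oic acid (CNP0216809.1)
Conditions: AcOH–H2O (4:1), 40 °C
Reagents that add atoms: none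
Why: Mild acid hydrolysis of a terminal acetonide, under conditions that should neither dehydrate the tertiary 8α-alcohol nor ionise the allylic C14 alcohol.

**Compound list**
1 | geraniol | CC(C)=CCC/C(C)=C/CO | starting material
2 | geranyl tert-butyldiphenylsilyl ether | CC(C)=CCC/C(C)=C/CO[Si](c1ccccc1)(c1ccccc1)C(C)(C)C | intermediate
3 | (2E,6E)-8-(tert-butyldiphenylsilyloxy)-2,6-dimethylocta-2,6-dien-1-ol | OC/C(C)=C/CC/C(C)=C/CO[Si](c1ccccc1)(c1ccccc1)C(C)(C)C | intermediate
4 | (2E,6E)-8-bromo-3,7-dimethylocta-2,6-dienyl tert-butyldiphenylsilyl ether | BrC/C(C)=C/CC/C(C)=C/CO[Si](c1ccccc1)(c1ccccc1)C(C)(C)C | intermediate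
5 | ethyl 2-methylacetoacetate | CCOC(=O)C(C)C(C)=O | starting material
6 | (−)-8-phenylmenthol, (1R,2S,5R) | O[C@@H]1C[C@H](C)CC[C@H]1C(C)(C)c1ccccc1 | starting material
7 | (−)-8-phenylmenthyl 2-methyl-3-oxobutanoate | CC(=O)C(C)C(=O)O[C@@H]1C[C@H](C)CC[C@H]1C(C)(C)c1ccccc1 | intermediate
8 | lithium sodium dianion of 7 | [Li+].[Na+].[CH2-]C(=O)[C-](C)C(=O)O[C@@H]1C[C@H](C)CC[C@H]1C(C)(C)c1ccccc1 | intermediate
9 | (−)-8-phenylmenthyl (6E,10E)-12-(tert-butyldiphenylsilyloxy)-2,6,10-trimethyl-3-oxododeca-6,10-dienoate | CC(C(=O)CC/C(C)=C/CC/C(C)=C/CO[Si](c1ccccc1)(c1ccccc1)C(C)(C)C)C(=O)O[C@@H]1C[C@H](C)CC[C@H]1C(C)(C)c1ccccc1 | intermediate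
10 | (−)-8-phenylmenthyl 11-(tert-butyldiphenylsilyloxy)-3-oxo-12,13,14,15,16-pentanorlabd-8(17)-en-19-oate | CC(C)(C)[Si](c1ccccc1)(c1ccccc1)OC[C@@H]1[C@@]2(C)CCC(=O)[C@](C)(C(=O)O[C@@H]3C[C@H](C)CC[C@H]3C(C)(C)c3ccccc3)[C@@H]2CCC1=C | intermediate
11 | 3-(p-toluenesulfonylhydrazone) of 10 | CC(C)(C)[Si](c1ccccc1)(c1ccccc1)OC[C@@H]1[C@@]2(C)CCC(=NNS(=O)(=O)c3ccc(C)cc3)[C@](C)(C(=O)O[C@@H]3C[C@H](C)CC[C@H]3C(C)(C)c3ccccc3)[C@@H]2CCC1=C | intermediate
12 | (−)-8-phenylmenthyl 11-(tert-butyldiphenylsilyloxy)-12,13,14,15,16-pentanorlabd-8(17)-en-19-oate | CC(C)(C)[Si](c1ccccc1)(c1ccccc1)OC[C@@H]1[C@@]2(C)CCC[C@](C)(C(=O)O[C@@H]3C[C@H](C)CC[C@H]3C(C)(C)c3ccccc3)[C@@H]2CCC1=C | intermediate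
13 | (−)-8-phenylmenthyl 11-hydroxy-12,13,14,15,16-pentanorlabd-8(17)-en-19-oate | OC[C@@H]1[C@@]2(C)CCC[C@](C)(C(=O)O[C@@H]3C[C@H](C)CC[C@H]3C(C)(C)c3ccccc3)[C@@H]2CCC1=C | intermediate
14 | (−)-8-phenylmenthyl 11-oxo-12,13,14,15,16-pentanorlabd-8(17)-en-19-oate | O=C[C@@H]1[C@@]2(C)CCC[C@](C)(C(=O)O[C@@H]3C[C@H](C)CC[C@H]3C(C)(C)c3ccccc3)[C@@H]2CCC1=C | intermediate
15 | (−)-8-phenylmenthyl 13,14,15,16-tetranorlabda-8(17),11-dien-19-oate | C=C[C@@H]1[C@@]2(C)CCC[C@](C)(C(=O)O[C@@H]3C[C@H](C)CC[C@H]3C(C)(C)c3ccccc3)[C@@H]2CCC1=C | intermediate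
16 | (−)-8-phenylmenthyl 8α,17-epoxy-13,14,15,16-tetranorlabd-11-en-19-oate | C=C[C@@H]1[C@@]2(C)CCC[C@](C)(C(=O)O[C@@H]3C[C@H](C)CC[C@H]3C(C)(C)c3ccccc3)[C@@H]2CC[C@]14CO4 | intermediate
17 | (S)-but-3-ene-1,2-diol | C=C[C@H](O)CO | starting material
18 | (S)-2,2-dimethyl-4-vinyl-1,3-dioxolane | C=C[C@H]1COC(C)(C)O1 | intermediate
19 | (4R)-4-(1,2-dibromoethyl)-2,2-dimethyl-1,3-dioxolane | BrCC(Br)[C@H]1COC(C)(C)O1 | intermediate
20 | (4R)-4-(1-bromovinyl)-2,2-dimethyl-1,3-dioxolane | C=C(Br)[C@H]1COC(C)(C)O1 | intermediate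
21 | 12-(9-borabicyclo[3.3.1]nonan-9-yl) derivative of 16 (C11–C12 saturated) | B1(CC[C@@H]2[C@@]3(C)CCC[C@](C)(C(=O)O[C@@H]4C[C@H](C)CC[C@H]4C(C)(C)c4ccccc4)[C@@H]3CC[C@]25CO5)C2CCCC1CCC2 | intermediate
22 | (−)-8-phenylmenthyl (14S)-8α,17-epoxy-14,15-(isopropylidenedioxy)labd-13(16)-en-19-oate | C=C(CC[C@@H]1[C@@]2(C)CCC[C@](C)(C(=O)O[C@@H]3C[C@H](C)CC[C@H]3C(C)(C)c3ccccc3)[C@@H]2CC[C@]14CO4)[C@H]1COC(C)(C)O1 | intermediate
23 | (14S)-14,15-(isopropylidenedioxy)labd-13(16)-ene-8α,19-diol | C=C(CC[C@@H]1[C@@]2(C)CCC[C@](C)(CO)[C@@H]2CC[C@@]1(C)O)[C@H]1COC(C)(C)O1 | intermediate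
24 | (14S)-8α-hydroxy-14,15-(isopropylidenedioxy)labd-13(16)-en-19-al | C=C(CC[C@@H]1[C@@]2(C)CCC[C@](C)(C=O)[C@@H]2CC[C@@]1(C)O)[C@H]1COC(C)(C)O1 | intermediate
25 | (14S)-8α-hydroxy-14,15-(isopropylidenedioxy)labd-13(16)-en-19-oic acid | C=C(CC[C@@H]1[C@@]2(C)CCC[C@](C)(C(=O)O)[C@@H]2CC[C@@]1(C)O)[C@H]1COC(C)(C)O1 | intermediate
26 | (14S)-8α,14,15-trihydroxylabd-13(16)-en-19-oic acid (CNP0216809.1) | C=C(CC[C@@H]1[C@@]2(C)CCC[C@](C)(C(=O)O)[C@@H]2CC[C@@]1(C)O)[C@H](O)CO | target

Total step count: 20.
Longest linear sequence: 16 steps (1, 2, 3, 5, 6, 7, 8, 9, 10, 11, 12, 16, 17, 18, 19, 20).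

**Steps most likely to fail**

**Step 6.** The phenyl ring may shield the radical face only weakly, because two planar conformers of the unchelated radical compete. The copper-mediated termination may also take hydrogen from C7 or C9 instead of C17.

The fallback takes the quaternary centre out of the cascade and uses chelate control. It sets out from 4 and (+)-8-phenylmenthol F9 and comes back at 23.
- Transesterification of methyl acetoacetate with F9 gives (+)-8-phenylmenthyl acetoacetate F1.
- F1 is alkylated at its terminal methyl group with 4 (NaH, n-BuLi, THF) to the α-unsubstituted polyene β-keto ester F2.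
- Mn(OAc)3 with Yb(OTf)3 and Cu(OAc)2 in CF3CH2OH at 0 °C closes both rings through the metal-chelated radical, a mode in which this auxiliary is known to shield one face well. This gives the C4–H bicyclic β-keto ester F3.
- C-methylation of F3 (K2CO3, MeI, acetone) from the α face, away from the axial C10 methyl group, gives F10, the (+)-8-phenylmenthyl analogue of 10, which is taken on to 23 as in steps 7–12, 16 and 17.

**Step 8 (with step 7).** Condensation at the hindered C3 carbonyl may be slow, or the hydrazone may eliminate to a C2=C3 alkene instead of being reduced.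

The fallback is a Barton–McCombie deoxygenation. It sets out from 10 and comes back at 12.
- NaBH4 in MeOH gives the equatorial 3β-alcohol F4.
- 1,1'-Thiocarbonyldiimidazole with DMAP, under neutral conditions that avoid retro-aldol opening, gives the 3β-imidazolylthiocarbonyl ester F5.
- Bu3SnH with AIBN in toluene at reflux replaces the C3–O bond by C3–H and gives 12.

**Step 12.** Facial selectivity of the peracid at the exocyclic alkene may be poor, which would erode the C8 configuration.

The fallback forms the C8–O bond by radical hydration instead of epoxidation and hydride opening. It sets out from 15 and comes back at 23.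
- Mukaiyama hydration of 15 (Co(acac)2, PhSiH3, O2, THF) transfers a hydrogen atom selectively to the 1,1-disubstituted alkene. The tertiary C8 radical should take up oxygen on the α face, away from the axial C10 methyl group, to give the 8α-alcohol F6.
- Hydroboration of the vinyl group with 9-BBN gives the borane F7, which is coupled with 20 as in step 16 to the 8α-hydroxy ester F8.
- LiAlH4 then removes the auxiliary from F8 and gives 23.

**Further compounds**
F1 | step 6 | (+)-8-phenylmenthyl acetoacetate | CC(=O)CC(=O)O[C@H]1C[C@@H](C)CC[C@@H]1C(C)(C)c1ccccc1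
F2 | step 6 | (+)-8-phenylmenthyl (6E,10E)-12-(tert-butyldiphenylsilyloxy)-6,10-dimethyl-3-oxododeca-6,10-dienoate | O=C(CC/C(C)=C/CC/C(C)=C/CO[Si](c1ccccc1)(c1ccccc1)C(C)(C)C)CC(=O)O[C@H]1C[C@@H](C)CC[C@@H]1C(C)(C)c1ccccc1
F3 | step 6 | (+)-8-phenylmenthyl 11-(tert-butyldiphenylsilyloxy)-3-oxo-12,13,14,15,16,18-hexanorlabd-8(17)-en-19-oate (C4 epimerisable) | CC(C)(C)[Si](c1ccccc1)(c1ccccc1)OC[C@@H]1[C@@]2(C)CCC(=O)C(C(=O)O[C@H]3C[C@@H](C)CC[C@@H]3C(C)(C)c3ccccc3)[C@@H]2CCC1=C
F4 | step 8 | (−)-8-phenylmenthyl 11-(tert-butyldiphenylsilyloxy)-3β-hydroxy-12,13,14,15,16-pentanorlabd-8(17)-en-19-oate | CC(C)(C)[Si](c1ccccc1)(c1ccccc1)OC[C@@H]1[C@@]2(C)CC[C@H](O)[C@](C)(C(=O)O[C@@H]3C[C@H](C)CC[C@H]3C(C)(C)c3ccccc3)[C@@H]2CCC1=C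
F5 | step 8 | 3β-O-(imidazol-1-ylthiocarbonyl) derivative of F4 | CC(C)(C)[Si](c1ccccc1)(c1ccccc1)OC[C@@H]1[C@@]2(C)CC[C@H](OC(=S)n3ccnc3)[C@](C)(C(=O)O[C@@H]3C[C@H](C)CC[C@H]3C(C)(C)c3ccccc3)[C@@H]2CCC1=C
F6 | step 12 | (−)-8-phenylmenthyl 8α-hydroxy-13,14,15,16-tetranorlabd-11-en-19-oate | C=C[C@@H]1[C@@]2(C)CCC[C@](C)(C(=O)O[C@@H]3C[C@H](C)CC[C@H]3C(C)(C)c3ccccc3)[C@@H]2CC[C@@]1(C)O
F7 | step 12 | 12-(9-borabicyclo[3.3.1]nonan-9-yl) derivative of F6 (C11–C12 saturated) | B1(CC[C@@H]2[C@@]3(C)CCC[C@](C)(C(=O)O[C@@H]4C[C@H](C)CC[C@H]4C(C)(C)c4ccccc4)[C@@H]3CC[C@@]2(C)O)C2CCCC1CCC2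
F8 | step 12 | (−)-8-phenylmenthyl (14S)-8α-hydroxy-14,15-(isopropylidenedioxy)labd-13(16)-en-19-oate | C=C(CC[C@@H]1[C@@]2(C)CCC[C@](C)(C(=O)O[C@@H]3C[C@H](C)CC[C@H]3C(C)(C)c3ccccc3)[C@@H]2CC[C@@]1(C)O)[C@H]1COC(C)(C)O1
F9 | step 6 | (+)-8-phenylmenthol, (1S,2R,5S) | O[C@H]1C[C@@H](C)CC[C@@H]1C(C)(C)c1ccccc1
F10 | step 6 | (+)-8-phenylmenthyl 11-(tert-butyldiphenylsilyloxy)-3-oxo-12,13,14,15,16-pentanorlabd-8(17)-en-19-oate | CC(C)(C)[Si](c1ccccc1)(c1ccccc1)OC[C@@H]1[C@@]2(C)CCC(=O)[C@](C)(C(=O)O[C@H]3C[C@@H](C)CC[C@@H]3C(C)(C)c3ccccc3)[C@@H]2CCC1=C
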